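Freeze the two chain carriers at their steady state (the quasi-steady-state approximation) and the initiator at its charge, and each flask keeps one number: the first-order constant of substrate loss. I took carriers ending in pairs as the suspect termination, which puts that constant on the square root of c(initiator).

common to all: substrate 10 mM
- Sunday's: reagent 25 mM; scavenger 12 mM; initiator 0.10 mM; temperature −5 °C; run made earlier
- Wednesday's: reagent 25 mM; scavenger 12 mM; initiator 0.15 mM; temperature 17 °C; run made earlier
- winter: reagent 25.0 mM; scavenger 12.0 mM; initiator 0.20 mM; temperature 25 °C; time 2.5 h
- dawn: reagent 25.0 mM; scavenger 12.0 mM; initiator 0.20 mM; temperature −15 °C; time 4.0 h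

- Sunday's (time / h: product / %, substrate / %): 0.833: 0, 97; 3.00: 3, 98; 6.00: 0, 94; 8.00: 7, 86; 12.0: 6, 93
- Wednesday's (time / h: product / %, substrate / %): 0.200: 3, 97; 0.667: 6, 91; 1.33: 12, 84; 2.00: 17, 86; 2.50: 23, 77

(scatter of a reading: 2 percentage points)

- in percentages every species weighs as the substrate in it: one ended chains A counts as two
- for product the crystals are counted in
- for released group the idle adduct is counted in
- as a solid, counted per litre of solution: crystals
- on the list of suspects stand: first chain carrier -> ended carrier; reagent + first chain carrier -> product + second chain carrier; substrate + released group <-> idle adduct; substrate + initiating radical -> capped initiator + first chain carrier; scavenger + released group -> scavenged by-product; crystals <-> product; 2 first chain carrier -> ended chains A; substrate + second chain carrier -> released group + first chain carrier; 2 second chain carrier -> ended chains B; initiator -> 2 initiating radical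

- the flask that ends with the higher amount of product, in percent of the substrate charged, or "neither" when 2 percentage points or less lies between them (winter / dawn / neither)
- final product, as a percentage of the substrate charged, in winter
- final product, as a percentage of the substrate charged, in dawn

I read the constant from the last substrate readings: 0.105 h⁻¹ in Wednesday's run and 0.00605 h⁻¹ in Sunday's. Sunday's rests on a loss of 7.00% with a scatter of 2 percentage points, so it is a rough reading. With the root of c(initiator) divided out, the two differed by a factor of 14.1, and I spread that factor evenly in the logarithm over temperature. This gave 0.316 h⁻¹ for the winter chain constant, the first-order constant of substrate loss at winter's temperature and c(initiator).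

So I drew winter's substrate curve with a slope of 3.16 mM h⁻¹ at the start. On that drawn curve substrate crossed its half at 2.19 h, earlier than the end at 2.5 h. I drew no knee, since the charges of reagent and scavenger stood at 2.50 and 1.20 times the substrate. My winter product came to 54.6%. For dawn the same reckoning from Sunday's run gave 0.00257 h⁻¹, a nearly straight line reaching 1.02%.

The forecast chose winter, with 47% there and 1% in dawn, a winter figure below mine; it called its apparent activation energy “poorly fixed by Sunday's noise”.

The flasks gave 48.6% in winter and 1.09% in dawn, so the richer flask was winter.

    first chain carrier → ended carrier (k = 0.699 s⁻¹, Ea = 68.0 kJ mol⁻¹)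
    reagent + first chain carrier → product + second chain carrier (k = 27100 M⁻¹ s⁻¹, Ea = 16.0 kJ mol⁻¹)
    substrate + released group ⇌ idle adduct, settled at all times (K = 210 M⁻¹, ΔH = −26.0 kJ mol⁻¹)
    substrate + initiating radical → capped initiator + first chain carrier (k = 1.89 × 10⁵ M⁻¹ s⁻¹, Ea = 24.0 kJ mol⁻¹)
    scavenger + released group → scavenged by-product (k = 0.423 M⁻¹ s⁻¹, Ea = 45.0 kJ mol⁻¹)
    crystals ⇌ product, rate k6*(cs6 - [product]) while solid is left; crystals form when [product] > cs6 (solubility = 3.50 mM, k = 0.00763 s⁻¹)
    2 first chain carrier → ended chains A (k = 2.00 × 10⁸ M⁻¹ s⁻¹, Ea = 14.0 kJ mol⁻¹)
    substrate + second chain carrier → released group + first chain carrier (k = 35800 M⁻¹ s⁻¹, Ea = 28.0 kJ mol⁻¹)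
    2 second chain carrier → ended chains B (k = 2.00 × 10⁸ M⁻¹ s⁻¹, Ea = 12.0 kJ mol⁻¹)
    initiator → 2 initiating radical (k = 7.05 × 10⁻⁶ s⁻¹, Ea = 108 kJ mol⁻¹)
    (constants at 25 °C)

At 1.07 h in winter, the step from substrate and second chain carrier used substrate 200 times as fast as capping by the initiating radical, and 93.9% of the initiator still stood at the end. Winter's 49.9% of substrate left corresponds to 0.278 h⁻¹, lower than my 0.316 h⁻¹. Scaled by the root to the same flask with 0.80 mM of initiator, my 0.316 h⁻¹ gives 20.6% of substrate left, and that flask held 22.1%.

(All runs were computed on assumed constants; the scatter is artificial.)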